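3 questions ask how much target survives in two flasks and which holds more, and I answer them with the shortfall of target at a late reading divided by the substrate charge.

| setting | north-east | west | south | winter | dawn |
|---|---|---|---|---|---|
| substrate | 0.045 M | 0.098 M | 0.24 M | 0.050 M | 0.20 M |
| partner | 0.40 M | 0.40 M | 0.40 M | 0.400 M | 0.400 M |
| temperature | 32 °C | 49 °C | 32 °C |  |  |
| remark | run made earlier | run made earlier | run made earlier | at 25 °C throughout | at 25 °C until 3.0 min, from then on at 55 °C |
| time |  |  |  | 10 min | 10 min |

- north-east (time / min: target / %): 0.417: 69.5; 1.00: 87.2; 2.00: 93.8; 5.00: 95.2
- west (time / s: target / %): 25.0: 73.5; 50.0: 87.2; 80.0: 93.6; 90.0: 94.9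
- south (time / min: target / %): 0.417: 46.9; 1.00: 60.2; 2.00: 71.0; 5.00: 82.1

(standard deviation of a reading: 0.5 percentage points)

- steps that have been proposed: substrate + partner <-> target + released group; released group -> by-product carried off; target + released group -> side product

- which of the two ends with the higher amount of target, in percent of the substrate charged ("neither" if they lie within 2 percentage points) (winter / dawn / neither)
- target at the end, in percent of the substrate charged, winter
- target at the end, in percent of the substrate charged, dawn

My bench rule is that a loss between two products takes a share that grows in step with the charge, provided the partner stays roughly constant, the pseudo-first-order picture, which wants about ten times the substrate. The north-east run, with a ratio of 8.89, gives the loss per molar 1.07 M⁻¹, read at 32 °C. The west run, at a ratio of 4.08 and with target still rising from 93.6 % to 94.9 % between its last two readings, gives no settled loss, so I leave it out and carry the north-east value unchanged to flasks at other temperatures, working in powers of ten: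

power of ten of the north-east loss share = −1.32

power of ten of the charge step to winter = 0.0458

winter's loss share, from the sum of the two = 5.33 %

Winter, with a ratio of 8.00, then holds 94.7 % of target by my reckoning. Dawn by the same rule holds 78.7 %, but its ratio is 2.00, and the south run, at 1.67, marks the border: its shortfall per molar is 0.746 M⁻¹ while target is still rising, a factor 0.697 of the north-east value at the same temperature. For dawn I therefore take the south value, which gives 85.1 %, and I commit to that figure as an estimate that carries a reading from 32 °C to a flask at other temperatures.

The forecast says winter, with 91 % for winter and 87 % for dawn, the latter higher than my figure: “The gap is small but favours winter, with real uncertainty.”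

    substrate + partner ⇌ target + released group (K = 0.420, k = 0.0950 M⁻¹ s⁻¹, Ea = 65.0 kJ mol⁻¹, ΔH = −90.0 kJ mol⁻¹)
    released group → by-product carried off (k = 0.0300 s⁻¹, Ea = 87.0 kJ mol⁻¹)
    target + released group → side product (k = 0.0630 M⁻¹ s⁻¹, Ea = 48.0 kJ mol⁻¹)
    (constants at 25 °C)

The flask gives 93.1 % in winter and 83.0 % in dawn, so winter leads by 10 percentage points, as the forecast said; against that gap, winter's answer has moved by 5 points at 0.0988 M of substrate. The neighbour, like dawn but charged with 0.12 M of substrate, has 3.33 equiv of partner, and the same reckoning gives 91.0 % of target with the south value and 87.2 % with the north-east value. That flask ends with 87.3 % of target, 12.7 % of side product and 70 % of its partner left.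

(Readings and results stem from a simulated flask for substances that don't exist.)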